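**Retrosynthetic overview**
- The only ring, the benzene ring, is bought intact as 2-methoxyresorcinol 1, so no ring is formed.
- Key disconnection: the aryl–CH2 bond, joining aryl bromide 2 (from 1 by monobromination) to the β-carbon of a propanoate that acts as a nucleophile (a homoenolate).
- The homoenolate already carries the C18 ester: octadecan-1-ol 3 and 3-bromopropanoic acid 4 give bromoester 5, and zinc insertion gives zinc homoenolate 6.
- Negishi coupling of 6 with unprotected 2 gives target 7 directly, with no protecting groups and no esterification after the C–C bond is made.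

Assumption: the target has no stereocentre and no stereogenic double bond, so it is achiral and no stereocontrol is needed.

**Route**

Step 1
Reactants: 1 2-methoxybenzene-1,3-diol (2-methoxyresorcinol)
Product: 2 4-bromo-2-methoxybenzene-1,3-diol
Conditions: NBS (1.0 equiv, added slowly), MeCN, −30 → 0 °C, dark
Reagents that add atoms: N-bromosuccinimide, O=C1CCC(=O)N1Br
Why: Electrophilic aromatic bromination; C4 and C6 of 1 are equivalent and each is ortho to one OH and para to the other, while C5 is meta to both, so one equivalent of NBS at low temperature gives the single monobromide.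

Step 2
Reactants: 3 octadecan-1-ol; 4 3-bromopropanoic acid
Product: 5 octadecyl 3-bromopropanoate
Conditions: TsOH·H2O (5 mol %), toluene, reflux, Dean–Stark
Reagents that add atoms: none
Why: Fischer esterification driven by azeotropic removal of water; the acidic medium avoids the loss of HBr to the acrylate that a base-mediated acylation would risk.

Step 3
Reactants: 5 octadecyl 3-bromopropanoate; 2 4-bromo-2-methoxybenzene-1,3-diol
Product: 7 octadecyl 3-(2,4-dihydroxy-3-methoxyphenyl)propanoate, via zinc homoenolate 6 (not isolated)
Conditions: Zn dust (activated with BrCH2CH2Br and TMSCl), LiCl, THF, 50 °C, 12 h; then the decanted solution of 6 (2.5 equiv) added over 2 h to 2, Pd(OAc)2 (2 mol %), SPhos (4 mol %), THF, 25 → 40 °C; sat. aq NH4Cl work-up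
Reagents that add atoms: none
Why: Negishi cross-coupling in which the carbonyl-chelated zinc homoenolate 6 transfers its β-carbon to the aryl–palladium bromide formed when zerovalent palladium (from Pd(OAc)2 and SPhos) inserts into the C–Br bond of 2; alkylzinc halides added slowly are expected to transmetalate faster than the phenolic O–H groups protonate them, so the phenols and the ester survive and the target forms directly.

**Compound list**
1 | 2-methoxybenzene-1,3-diol (2-methoxyresorcinol) | COc1c(O)cccc1O | starting material
2 | 4-bromo-2-methoxybenzene-1,3-diol | COc1c(O)ccc(Br)c1O | intermediate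
3 | octadecan-1-ol | CCCCCCCCCCCCCCCCCCO | starting material
4 | 3-bromopropanoic acid | OC(=O)CCBr | starting material
5 | octadecyl 3-bromopropanoate | CCCCCCCCCCCCCCCCCCOC(=O)CCBr | intermediate
6 | bromo[3-(octadecyloxy)-3-oxopropyl]zinc (zinc homoenolate) | CCCCCCCCCCCCCCCCCCOC(=O)CC[Zn]Br | intermediate
7 | octadecyl 3-(2,4-dihydroxy-3-methoxyphenyl)propanoate | CCCCCCCCCCCCCCCCCCOC(=O)CCc1ccc(O)c(OC)c1O | target

**Step count**
Total steps: 3. Longest linear sequence: 2 (step 1 or step 2, then step 3).

**Steps most likely to fail**

Step 3 is the riskiest. The two free phenols may quench 6 before it couples, oxidative addition into the very electron-rich bromide may be slow, and the ortho-hydroxy ester may close to the dihydrocoumarin. The fallback sets out from 2. It is O-benzylated (BnBr, K2CO3, DMF, 25 °C) to 1,3-bis(benzyloxy)-4-bromo-2-methoxybenzene F1. F1, which has no acidic protons, is coupled with 6 (1.3 equiv) under the same Pd(OAc)2/SPhos conditions to give octadecyl 3-[2,4-bis(benzyloxy)-3-methoxyphenyl]propanoate F2. Neutral hydrogenolysis (H2, Pd/C, EtOAc, 25 °C) removes both benzyl groups without touching the ester or promoting lactonisation, and the route is rejoined at 7.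

Step 1 is next. The activated ring may take a second bromine to give the 4,6-dibromide, or be oxidised by NBS. The fallback sets out from 1 and fixes the mono-substitution by directed ortho-metalation instead of electrophilic substitution. Compound 1 is protected (MOMCl, iPr2NEt, CH2Cl2) as 2-methoxy-1,3-bis(methoxymethoxy)benzene F3. F3 is lithiated once at the position ortho to a methoxymethoxy group (n-BuLi, THF, 0 °C) and quenched with BrCl2CCCl2Br to give 1-bromo-3-methoxy-2,4-bis(methoxymethoxy)benzene F4. Acetal cleavage (HCl, MeOH, 25 °C) returns to the route at 2.

Step 2 is the least risky. Possible problems are partial loss of HBr to the acrylate or incomplete esterification of the waxy alcohol. The fallback sets out from 3. It is acylated with acryloyl chloride (Et3N, CH2Cl2, 0 °C) to octadecyl prop-2-enoate F5, which is also sold as stearyl acrylate. Conjugate hydrobromination (HBr, 33 % in AcOH, 0 → 25 °C) places bromine on the β-carbon and returns to the route at 5.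

**Further compounds**
F1 | step 3 | 1,3-bis(benzyloxy)-4-bromo-2-methoxybenzene | COc1c(OCc2ccccc2)ccc(Br)c1OCc1ccccc1
F2 | step 3 | octadecyl 3-[2,4-bis(benzyloxy)-3-methoxyphenyl]propanoate | CCCCCCCCCCCCCCCCCCOC(=O)CCc1ccc(OCc2ccccc2)c(OC)c1OCc1ccccc1
F3 | step 1 | 2-methoxy-1,3-bis(methoxymethoxy)benzene | COCOc1cccc(OCOC)c1OC
F4 | step 1 | 1-bromo-3-methoxy-2,4-bis(methoxymethoxy)benzene | COCOc1ccc(Br)c(OCOC)c1OC
F5 | step 2 | octadecyl prop-2-enoate | CCCCCCCCCCCCCCCCCCOC(=O)C=C
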